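**Strategy.** The quinone ring is cut into a phthaloyl unit (the C1 and C4 carbonyls on the 5,8-dioxygenated benzo ring) and the two-carbon C2=C3 unit, which is a terminal alkyne that already carries the whole side chain with both stereocentres. A phthaloylcobalt metallacycle, made by insertion of monovalent cobalt into a 3,6-bis(silyloxy)benzocyclobutenedione, takes up this alkyne and forms the C1–C2 and C3–C4 ring bonds in one operation. The step exploits the symmetry of the 5,8-dioxygenated benzo ring: either orientation of alkyne insertion gives the same naphthoquinone, so no regiocontrol is needed. Buffered fluoride then unveils the naphthazarin.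

Key step: step 12

Assumptions: (R)-2-methylbutanoic acid (20) is bought as the single enantiomer. The naphthazarin tautomers of 23 interconvert freely, so the drawn tautomer stands for the compound. The cobalt complexes are drawn with dative bonds as formal charges.

**Step 1**
Reactants: 1 2-bromo-1,4-dimethoxybenzene; 2 1,1-diethoxyethene
Product: 5 3,6-dimethoxybenzocyclobutenone, via 3,6-dimethoxybenzyne 3 (not isolated), via 1,1-diethoxy-3,6-dimethoxybenzocyclobutene 4 (not isolated)
Conditions: NaNH2 (2.5 equiv), 2 (3 equiv), THF, reflux; then 1 M HCl, THF, rt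
Reagents that add atoms: water O
Why: NaNH2 removes the proton between Br and OMe and bromide loss gives the symmetric aryne 3, which undergoes a [2+2] cycloaddition with the electron-rich ketene acetal (benzyne–ketene acetal cycloaddition), and the ketal 4 is hydrolysed by acid on work-up.

**Step 2**
Reactants: 5 3,6-dimethoxybenzocyclobutenone
Product: 6 2,2-dibromo-3,6-dimethoxybenzocyclobutenone
Conditions: NBS (2.2 equiv), (PhCO2)2 (cat.), PhCF3, reflux
Reagents that add atoms: N-bromosuccinimide O=C1CCC(=O)N1Br
Why: Wohl–Ziegler radical bromination at the only benzylic methylene, which is also alpha to the carbonyl, should give the gem-dibromide without any need to enolise the strained ketone.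

**Step 3**
Reactants: 6 2,2-dibromo-3,6-dimethoxybenzocyclobutenone
Product: 7 3,6-dimethoxybenzocyclobutene-1,2-dione
Conditions: AgOCOCF3 (2.2 equiv), MeCN/H2O, 50 °C
Reagents that add atoms: water O
Why: Silver-assisted hydrolysis of the alpha,alpha-dibromo ketone (gem-dihalide hydrolysis) should unveil the second carbonyl of the 1,2-dione.

**Step 4**
Reactants: 7 3,6-dimethoxybenzocyclobutene-1,2-dione
Product: 8 3,6-dihydroxybenzocyclobutene-1,2-dione
Conditions: BBr3 (3 equiv), CH2Cl2, −78 to 0 °C; then H2O
Reagents that add atoms: none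
Why: BBr3 should cleave both aryl methyl ethers (Lewis-acid ether cleavage, assisted by the neighbouring carbonyls) while the acid-stable dione survives.

**Step 5**
Reactants: 8 3,6-dihydroxybenzocyclobutene-1,2-dione
Product: 9 3,6-bis(tert-butyldimethylsilyloxy)benzocyclobutene-1,2-dione
Conditions: TBSOTf (2.4 equiv), 2,6-lutidine (3 equiv), CH2Cl2, −78 to 0 °C
Reagents that add atoms: tert-butyldimethylsilyl triflate CC(C)(C)[Si](C)(C)OS(=O)(=O)C(F)(F)F
Why: Silylation of both phenols with a silyl triflate and a non-nucleophilic base avoids nucleophilic opening of the electrophilic four-membered dione and installs groups that fluoride removes at the end.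

**Step 6**
Reactants: 9 3,6-bis(tert-butyldimethylsilyloxy)benzocyclobutene-1,2-dione
Product: 11 chloro(dimethylglyoxime)(pyridine)[3,6-bis(tert-butyldimethylsilyloxy)phthaloyl]cobalt, via chlorobis(triphenylphosphine)[3,6-bis(tert-butyldimethylsilyloxy)phthaloyl]cobalt 10 (not isolated)
Conditions: ClCo(PPh3)3 (1.05 equiv), PhCl, rt; then dimethylglyoxime (1.2 equiv), pyridine, rt
Reagents that add atoms: chlorotris(triphenylphosphine)cobalt Cl[Co-3]([P+](c1ccccc1)(c1ccccc1)c1ccccc1)([P+](c1ccccc1)(c1ccccc1)c1ccccc1)[P+](c1ccccc1)(c1ccccc1)c1ccccc1; dimethylglyoxime CC(=NO)C(C)=NO; pyridine c1ccncc1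
Why: Oxidative addition of monovalent cobalt into the strained C(=O)–C(=O) bond gives the five-membered phthaloyl metallacycle of trivalent cobalt 10, and exchange of both phosphines for dimethylglyoxime and pyridine should give the air-stable, alkyne-reactive complex 11.

**Step 7**
Reactants: 12 2-methylbut-3-en-2-ol; 13 N-methoxy-N-methylacrylamide
Product: 14 (E)-4-hydroxy-N-methoxy-N,4-dimethylpent-2-enamide
Conditions: second-generation Hoveyda–Grubbs catalyst RuCl2(H2IMes)(=CH-C6H4-2-OiPr) (5 mol %), 12 (3 equiv), CH2Cl2, 40 °C
Reagents that add atoms: none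
Why: Olefin cross-metathesis between two slowly homodimerising partners, driven by loss of ethene and by an excess of the cheap alcohol 12, should give the conjugated (E)-enamide under thermodynamic control.

**Step 8**
Reactants: 14 (E)-4-hydroxy-N-methoxy-N,4-dimethylpent-2-enamide; 15 ethynyltrimethylsilane
Product: 17 (E)-6-hydroxy-6-methyl-1-(trimethylsilyl)hept-4-en-1-yn-3-one, via lithium (trimethylsilyl)acetylide 16 (not isolated)
Conditions: 15 (2.5 equiv), n-BuLi (2.4 equiv), THF, −78 °C; then 14, −78 to −20 °C; aq NH4Cl
Reagents that add atoms: none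
Why: Weinreb ketone synthesis, in which the acetylide 16 (one equivalent is consumed by the tertiary OH) adds once to the N-methoxy-N-methylamide and the stable chelate collapses to the ynone only on quench.

**Step 9**
Reactants: 17 (E)-6-hydroxy-6-methyl-1-(trimethylsilyl)hept-4-en-1-yn-3-one
Product: 18 (3E,5R)-2-methyl-7-(trimethylsilyl)hept-3-en-6-yne-2,5-diol
Conditions: Ru[(R,R)-TsNCH(Ph)CH(Ph)NH](p-cymene) (2 mol %), i-PrOH, 25 °C
Reagents that add atoms: none
Why: Noyori asymmetric transfer hydrogenation of an alkynyl ketone, in which the alkynyl group takes the site beside the η6-arene of the catalyst so that the (R,R)-ligand should deliver hydride to the face that gives the (R)-propargylic alcohol, with C=O reduced in preference to the conjugated C=C.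

**Step 10**
Reactants: 18 (3E,5R)-2-methyl-7-(trimethylsilyl)hept-3-en-6-yne-2,5-diol
Product: 19 (3E,5R)-2-methylhept-3-en-6-yne-2,5-diol
Conditions: K2CO3 (0.3 equiv), MeOH, 0 °C to rt
Reagents that add atoms: none
Why: Base-catalysed methanolysis of the alkynyl C–Si bond (protodesilylation) should free the terminal alkyne without touching the stereocentre.

**Step 11**
Reactants: 19 (3E,5R)-2-methylhept-3-en-6-yne-2,5-diol; 20 (R)-2-methylbutanoic acid
Product: 21 (3R,4E)-6-hydroxy-6-methylhept-4-en-1-yn-3-yl (2R)-2-methylbutanoate
Conditions: EDC·HCl (1.3 equiv), DMAP (0.1 equiv), CH2Cl2, 0 °C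
Reagents that add atoms: none
Why: Steglich esterification should acylate the secondary alcohol in preference to the hindered tertiary one, the carbinol configuration being retained because its C–O bond is not broken, and low temperature with catalytic DMAP should keep the alpha-stereocentre of the acid intact.

**Step 12**
Reactants: 11 chloro(dimethylglyoxime)(pyridine)[3,6-bis(tert-butyldimethylsilyloxy)phthaloyl]cobalt; 21 (3R,4E)-6-hydroxy-6-methylhept-4-en-1-yn-3-yl (2R)-2-methylbutanoate
Product: 22 (1R,2E)-1-[5,8-bis(tert-butyldimethylsilyloxy)-1,4-dioxo-1,4-dihydronaphthalen-2-yl]-4-hydroxy-4-methylpent-2-en-1-yl (2R)-2-methylbutanoate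
Conditions: 11 (1.3 equiv), CoCl2·6H2O (1.5 equiv), MeCN, 70 °C
Reagents that add atoms: none
Why: CoCl2·6H2O assists loss of a ligand from the trivalent cobalt of 11, the terminal alkyne of 21 coordinates and inserts into one Co–acyl bond to give a benzo-fused seven-membered cobaltacycle, and C–C reductive elimination then releases the quinone and monovalent cobalt. The closest known reaction is the naphthoquinone synthesis from phthaloylcobalt dimethylglyoxime complexes and terminal alkynes. The six-membered quinone ring is closed by migratory insertion followed by reductive elimination, a formal [4+2] annulation of the four-carbon phthaloyl unit with the two alkyne carbons. No stereocentre is created, and the (R)-carbinol and (R)-alpha-methyl centres lie outside the reacting atoms and are carried through unchanged. The step needs chemoselectivity for the alkyne over the trans-alkene, which is secured because only the alkyne inserts into the Co–acyl bond, and it needs no regiocontrol because the 3,6-disubstituted phthaloyl unit is symmetric. Partial loss of a silyl ether under these conditions would be harmless, since step 13 removes both.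

**Step 13**
Reactants: 22 (1R,2E)-1-[5,8-bis(tert-butyldimethylsilyloxy)-1,4-dioxo-1,4-dihydronaphthalen-2-yl]-4-hydroxy-4-methylpent-2-en-1-yl (2R)-2-methylbutanoate
Product: 23 (1R,2E)-1-(5,8-dihydroxy-1,4-dioxo-1,4-dihydronaphthalen-2-yl)-4-hydroxy-4-methylpent-2-en-1-yl (2R)-2-methylbutanoate
Conditions: TBAF (2.5 equiv), AcOH (3 equiv), THF, 0 °C
Reagents that add atoms: none
Why: Buffered fluoride should cleave the two aryl silyl ethers, which are labile because they sit peri to the quinone carbonyls, without affecting the secondary ester, the tertiary allylic alcohol or the alkene (fluoride desilylation).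

**Compound list**

1 | 2-bromo-1,4-dimethoxybenzene | COc1ccc(OC)c(Br)c1 | starting material
2 | 1,1-diethoxyethene (ketene diethyl acetal) | C=C(OCC)OCC | starting material
3 | 3,6-dimethoxybenzyne | COC1=CC=C(OC)C#C1 | intermediate
4 | 1,1-diethoxy-3,6-dimethoxybenzocyclobutene | CCOC1(OCC)Cc2c(OC)ccc(OC)c21 | intermediate
5 | 3,6-dimethoxybenzocyclobutenone | COc1ccc(OC)c2c1CC2=O | intermediate
6 | 2,2-dibromo-3,6-dimethoxybenzocyclobutenone | COc1ccc(OC)c2c1C(Br)(Br)C2=O | intermediate
7 | 3,6-dimethoxybenzocyclobutene-1,2-dione | COc1ccc(OC)c2c1C(=O)C2=O | intermediate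
8 | 3,6-dihydroxybenzocyclobutene-1,2-dione | Oc1ccc(O)c2c1C(=O)C2=O | intermediate
9 | 3,6-bis(tert-butyldimethylsilyloxy)benzocyclobutene-1,2-dione | CC(C)(C)[Si](C)(C)Oc1ccc(O[Si](C)(C)C(C)(C)C)c2c1C(=O)C2=O | intermediate
10 | chlorobis(triphenylphosphine)[3,6-bis(tert-butyldimethylsilyloxy)phthaloyl]cobalt (five-membered acyl metallacycle of trivalent cobalt) | CC(C)(C)[Si](C)(C)Oc1ccc(O[Si](C)(C)C(C)(C)C)c2c1C(=O)[Co-2](Cl)([P+](c1ccccc1)(c1ccccc1)c1ccccc1)([P+](c1ccccc1)(c1ccccc1)c1ccccc1)C2=O | intermediate
11 | chloro(dimethylglyoxime)(pyridine)[3,6-bis(tert-butyldimethylsilyloxy)phthaloyl]cobalt (octahedral trivalent cobalt, neutral N,N-bound dimethylglyoxime) | CC(C)(C)[Si](C)(C)Oc1ccc(O[Si](C)(C)C(C)(C)C)c2c1C(=O)[Co-3]1(Cl)([n+]3ccccc3)([N+](O)=C(C)C(C)=[N+]1O)C2=O | intermediate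
12 | 2-methylbut-3-en-2-ol | C=CC(C)(C)O | starting material
13 | N-methoxy-N-methylacrylamide | C=CC(=O)N(C)OC | starting material
14 | (E)-4-hydroxy-N-methoxy-N,4-dimethylpent-2-enamide | CON(C)C(=O)/C=C/C(C)(C)O | intermediate
15 | ethynyltrimethylsilane | C#C[Si](C)(C)C | starting material
16 | lithium (trimethylsilyl)acetylide | [Li]C#C[Si](C)(C)C | intermediate
17 | (E)-6-hydroxy-6-methyl-1-(trimethylsilyl)hept-4-en-1-yn-3-one | C[Si](C)(C)C#CC(=O)/C=C/C(C)(C)O | intermediate
18 | (3E,5R)-2-methyl-7-(trimethylsilyl)hept-3-en-6-yne-2,5-diol | C[Si](C)(C)C#C[C@H](O)/C=C/C(C)(C)O | intermediate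
19 | (3E,5R)-2-methylhept-3-en-6-yne-2,5-diol | C#C[C@H](O)/C=C/C(C)(C)O | intermediate
20 | (R)-2-methylbutanoic acid | CC[C@@H](C)C(=O)O | starting material
21 | (3R,4E)-6-hydroxy-6-methylhept-4-en-1-yn-3-yl (2R)-2-methylbutanoate | CC[C@@H](C)C(=O)O[C@H](/C=C/C(C)(C)O)C#C | intermediate
22 | (1R,2E)-1-[5,8-bis(tert-butyldimethylsilyloxy)-1,4-dioxo-1,4-dihydronaphthalen-2-yl]-4-hydroxy-4-methylpent-2-en-1-yl (2R)-2-methylbutanoate | CC[C@@H](C)C(=O)O[C@H](/C=C/C(C)(C)O)C1=CC(=O)c2c(O[Si](C)(C)C(C)(C)C)ccc(O[Si](C)(C)C(C)(C)C)c2C1=O | intermediate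
23 | (1R,2E)-1-(5,8-dihydroxy-1,4-dioxo-1,4-dihydronaphthalen-2-yl)-4-hydroxy-4-methylpent-2-en-1-yl (2R)-2-methylbutanoate | CC[C@@H](C)C(=O)O[C@H](/C=C/C(C)(C)O)C1=CC(=O)c2c(O)ccc(O)c2C1=O | target

Total step count: 13. Longest linear sequence: 8 steps (steps 1 to 6, then 12 and 13); the alkyne branch (steps 7 to 11) joins at step 12.

**Steps most likely to fail**

Step 12. What may go wrong: Lewis-acid-assisted ionisation, elimination or 1,3-acyloxy shift of the doubly activated (propargylic and allylic) carboxylate of 21 at 70 °C before the alkyne has inserted. Fallback: the order of events is changed so that the alkyne carries a free carbinol, which is a much poorer leaving group. Diol 19 is annulated with complex 11 (CoCl2·6H2O, MeCN, 70 °C) to give 5,8-bis(tert-butyldimethylsilyloxy)-2-[(1R,2E)-1,4-dihydroxy-4-methylpent-2-en-1-yl]naphthalene-1,4-dione F1. F1 is then acylated at the secondary alcohol with acid 20 (EDC·HCl, DMAP, CH2Cl2, 0 °C), which returns to the route at 22.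

Step 9. What may go wrong: insufficient discrimination between the alkynyl and alkenyl substituents during hydride transfer, which would erode the enantiomeric purity, or competing conjugate reduction. Fallback: the stereocentre is made by C–C bond formation instead of reduction. Alcohol 12 undergoes cross-metathesis with crotonaldehyde (second-generation Hoveyda–Grubbs catalyst, CH2Cl2, 40 °C) to give (E)-4-hydroxy-4-methylpent-2-enal F2. F2 then undergoes zinc–ProPhenol-catalysed enantioselective alkynylation with 15 (Me2Zn, toluene, 0 °C), using the ProPhenol enantiomer that delivers the alkynyl group to the Si face of the aldehyde; the sense would be confirmed by Mosher ester analysis. This returns to the route at 18 and bypasses 14 and 17.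

Step 2. What may go wrong: electrophilic bromination of the electron-rich dimethoxyarene ring competing with the radical benzylic bromination. Fallback: the ring is deactivated before bromination by bringing the ether cleavage forward and carrying the phenols as acetates. Ketone 5 is demethylated (BBr3, CH2Cl2) to 3,6-dihydroxybenzocyclobutenone F3 and acetylated (Ac2O, pyridine) to 3,6-diacetoxybenzocyclobutenone F4. F4 is dibrominated (NBS, radical initiator) to 2,2-dibromo-3,6-diacetoxybenzocyclobutenone F5 and hydrolysed (AgOCOCF3, MeCN/H2O) to 3,6-diacetoxybenzocyclobutene-1,2-dione F6. Acidic methanolysis of the acetates (HCl, MeOH) then returns to the route at 8, so that steps 3 and 4 are no longer needed.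

**Further compounds**

F1 | step 12 | 5,8-bis(tert-butyldimethylsilyloxy)-2-[(1R,2E)-1,4-dihydroxy-4-methylpent-2-en-1-yl]naphthalene-1,4-dione | O[C@H](/C=C/C(C)(C)O)C1=CC(=O)c2c(O[Si](C)(C)C(C)(C)C)ccc(O[Si](C)(C)C(C)(C)C)c2C1=O
F2 | step 9 | (E)-4-hydroxy-4-methylpent-2-enal | CC(C)(O)/C=C/C=O
F3 | step 2 | 3,6-dihydroxybenzocyclobutenone | Oc1ccc(O)c2c1CC2=O
F4 | step 2 | 3,6-diacetoxybenzocyclobutenone | CC(=O)Oc1ccc(OC(C)=O)c2c1CC2=O
F5 | step 2 | 2,2-dibromo-3,6-diacetoxybenzocyclobutenone | CC(=O)Oc1ccc(OC(C)=O)c2c1C(Br)(Br)C2=O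
F6 | step 2 | 3,6-diacetoxybenzocyclobutene-1,2-dione | CC(=O)Oc1ccc(OC(C)=O)c2c1C(=O)C2=O
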